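**Retrosynthetic overview**
- Target ⇐ acetolysis/β-elimination of a C3–O–C13 oxolane that masks both the C13 oxygen and the C3=C4 enone; the tertiary C15 alcohol is acetylated in the same pot.
- Ring C (azonane) ⇐ intramolecular N–C9 alkylation, carried out while the oxolane is still closed.
- Ring B plus the oxolane ⇐ one double Michael operation (oxa-Michael, then carbon Michael) on a 4,4-disubstituted cyclohexa-2,5-dienone; the C3 carbinol of an aldol unit relays its configuration to C12, C13 and C7.
- Dienone ⇐ oxidative dearomative para-allylation of a phenol; phenol aldol ⇐ boron aldol of 4-hydroxyphenylacetone with a Boc-protected β-amino aldehyde.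
- Ring order: ring A (the former phenol ring) → ring B + oxolane together → ring C → oxolane opened last.

Atom labels (fawcettimine numbering): N–C1–C2–C3=C4(–C5(=O)–C6–C7)–C12; C12–C11–C10–C9–N; ring A = C7, C8, C15(C16), C14, C13, C12; ring B = C4, C5, C6, C7, C12; ring C = N, C1, C2, C3, C4, C12, C11, C10, C9. The target is 7S,12S,13S,15S with an (E)-enone.
Assumption: the Ipc2BOTf antipode that gives the (3S) carbinol is taken to be the (+)-reagent; if the opposite sense is found, the (−)-reagent is used and nothing else changes.
Assumption: tert-butyl methyl(3-oxopropyl)carbamate is bought as a catalogue building block.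

**Step 1**
Reactants: 1 1-(4-hydroxyphenyl)propan-2-one; 2 tert-butyl methyl(3-oxopropyl)carbamate
Product: 3 tert-butyl [(3S,4R)-3-hydroxy-4-(4-hydroxyphenyl)-5-oxohexyl](methyl)carbamate
Conditions: (+)-Ipc2BOTf (2.4 equiv), i-Pr2NEt (2.6 equiv), CH2Cl2, −78 °C; then 2, −78 to −20 °C; MeOH, pH 7 buffer, 30% H2O2, 0 °C
Reagents that add atoms: none
Why: Paterson-type reagent-controlled boron aldol reaction, in which the more acidic benzylic CH2 gives the conjugated (Z)-enol borinate (the phenol is carried as its borinate), the closed Zimmerman–Traxler transition state gives the 3,4-syn adduct, and the isopinocampheyl ligands set C3 as S, which makes C4 R.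

**Step 2**
Reactants: 3 tert-butyl [(3S,4R)-3-hydroxy-4-(4-hydroxyphenyl)-5-oxohexyl](methyl)carbamate; 4 allyltrimethylsilane
Product: 5 tert-butyl {(3S,4R)-3-hydroxy-5-oxo-4-[4-oxo-1-(prop-2-en-1-yl)cyclohexa-2,5-dien-1-yl]hexyl}(methyl)carbamate
Conditions: PhI(OAc)2 (1.2 equiv), 4 (5 equiv), (CF3)2CHOH/CH2Cl2, −20 °C, 15 min; solid NaHCO3
Reagents that add atoms: none
Why: Oxidative Hosomi–Sakurai-type dearomatisation, in which the phenoxenium ion formed with PhI(OAc)2 is captured at the para carbon by the allylsilane to give the quaternary C12, which is not yet a stereocentre because its two enone arms are identical, while C3 and C4 are untouched.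

**Step 3**
Reactants: 5 tert-butyl {(3S,4R)-3-hydroxy-5-oxo-4-[4-oxo-1-(prop-2-en-1-yl)cyclohexa-2,5-dien-1-yl]hexyl}(methyl)carbamate
Product: 7 tricyclic diketone (ring A 15-ketone; ring B 5-ketone; C3–O–C13 oxolane; 12-allyl; all ring fusions cis; Boc(methyl)aminoethyl chain on the convex face at C3), via oxolane-fused cyclohexenone 6 (not isolated)
Conditions: t-BuOK (0.3 equiv), THF/t-BuOH 10:1, −40 to 0 °C; aq NH4Cl
Reagents that add atoms: none
Why: Proposed new method: the C3 alkoxide adds 5-exo-trig to either enone arm (reversible oxa-Michael), but only the adduct that leaves the C4 acetyl group cis to the remaining enone and the C2 chain on the convex face can close ring B by an irreversible 5-exo-trig enolate Michael addition, so the (3S,4R) aldol stereochemistry is relayed to C12, C13 and C7 with all ring fusions cis in one operation; the closest known reaction type is the base-mediated intramolecular oxa-Michael or carbon Michael desymmetrisation of 4,4-disubstituted cyclohexa-2,5-dienones.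

**Step 4**
Reactants: 7 tricyclic diketone
Product: 8 tricyclic tertiary alcohol (15-hydroxy-15-methyl with the hydroxyl cis to O13; 5-ketone and oxolane unchanged)
Conditions: MeMgBr (1.2 equiv), CH2Cl2/Et2O, −78 °C; aq NH4Cl
Reagents that add atoms: methylmagnesium bromide, C[Mg]Br
Why: Chelation-controlled Grignard addition, in which the six-membered ketone flanked by two CH2 groups reacts faster than the α-branched cyclopentanone and magnesium held between the C15 carbonyl and the oxolane oxygen leaves only the convex face open, so methyl enters anti to the two cis-fused five-membered rings and the C15 hydroxyl ends cis to O13.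

**Step 5**
Reactants: 8 tricyclic tertiary alcohol
Product: 10 primary alcohol (C11–C10–C9–OH chain on C12), via pinacol boronate 9 (not isolated)
Conditions: pinacolborane (3 equiv), RhCl(PPh3)3 (3 mol%), THF, 25 °C; then NaOH aq, 30% H2O2, 0 °C
Reagents that add atoms: pinacolborane, B1OC(C)(C)C(C)(C)O1 (boron unit present in 9 only); hydrogen peroxide, OO
Why: Catalysed anti-Markovnikov hydroboration then oxidation, in which rhodium-catalysed addition of pinacolborane to the terminal alkene outruns reduction of the ketone, and oxidation of the C–B bond gives the primary alcohol without touching any stereocentre.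

**Step 6**
Reactants: 10 primary alcohol
Product: 11 primary iodide (C9–I)
Conditions: I2, PPh3, imidazole, CH2Cl2, 0 to 25 °C
Reagents that add atoms: iodine, II
Why: Appel iodination, in which only the primary alcohol forms the alkoxyphosphonium ion and is displaced by iodide (SN2) while the tertiary alcohol does not react.

**Step 7**
Reactants: 11 primary iodide
Product: 13 tetracyclic amino ketone (ring C closed through N–C9; oxolane retained; 15-hydroxyl free), via secondary amine trifluoroacetate 12 (not isolated)
Conditions: CF3CO2H/CH2Cl2 1:4, 0 °C, 30 min; evaporate; then K2CO3 (5 equiv), MeCN, 60 °C, 0.002 M, syringe-pump addition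
Reagents that add atoms: none
Why: Boc cleavage then intramolecular SN2 N-alkylation under high dilution, in which the C2 chain and the C11 chain sit cis-1,3 on the convex face of the oxolane so that amine and iodide are preorganised for closure of the nine-membered ring C, and no stereocentre changes.

**Step 8**
Reactants: 13 tetracyclic amino ketone
Product: 15 target diacetate (13,15-diacetoxy (E)-enone), via triacetate ketone 14 (not isolated)
Conditions: Ac2O (10 equiv), TMSOTf (2.2 equiv), CH2Cl2, −20 to 0 °C; then Et3N (6 equiv), 25 °C; aq NaHCO3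
Reagents that add atoms: acetic anhydride, CC(=O)OC(C)=O
Why: Lewis-acid acetolysis of the oxolane then E1cB elimination, in which acetyl triflate acylates the ether oxygen, acetate opens the acyloxonium ion at C3 (C13 is neopentyl and keeps its C–O bond and configuration), the tertiary alcohol is acetylated under the same TMSOTf-promoted conditions, and triethylamine eliminates acetic acid from the β-acetoxy ketone to give the ring-enforced (E)-enone.

**Compound list**
1 | 1-(4-hydroxyphenyl)propan-2-one | CC(=O)Cc1ccc(O)cc1 | starting material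
2 | tert-butyl methyl(3-oxopropyl)carbamate | CN(CCC=O)C(=O)OC(C)(C)C | starting material
3 | tert-butyl [(3S,4R)-3-hydroxy-4-(4-hydroxyphenyl)-5-oxohexyl](methyl)carbamate (3,4-syn aldol) | CC(=O)[C@H](c1ccc(O)cc1)[C@@H](O)CCN(C)C(=O)OC(C)(C)C | intermediate
4 | allyltrimethylsilane | C=CC[Si](C)(C)C | starting material
5 | tert-butyl {(3S,4R)-3-hydroxy-5-oxo-4-[4-oxo-1-(prop-2-en-1-yl)cyclohexa-2,5-dien-1-yl]hexyl}(methyl)carbamate | CC(=O)[C@@H]([C@@H](O)CCN(C)C(=O)OC(C)(C)C)C1(CC=C)C=CC(=O)C=C1 | intermediate
6 | oxolane-fused cyclohexenone (C3–O–C13 oxolane cis-fused to the ring A enone; 12-allyl; 4-acetyl trans to the C2 chain; not isolated) | O1[C@H]2CC(=O)C=C[C@@]2(CC=C)[C@@H](C(C)=O)[C@@H]1CCN(C)C(=O)OC(C)(C)C | intermediate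
7 | tricyclic diketone (ring A 15-ketone, ring B 5-ketone and C3–O–C13 oxolane sharing C12; 12-allyl; H4, H7, H13 and allyl on the convex side; Boc(methyl)aminoethyl chain exo at C3) | O1[C@H]2CC(=O)C[C@H]3CC(=O)[C@@H]([C@@H]1CCN(C)C(=O)OC(C)(C)C)[C@]32CC=C | intermediate
8 | tricyclic tertiary alcohol (as 7, with 15-hydroxy-15-methyl, hydroxyl cis to O13) | O1[C@H]2C[C@@](C)(O)C[C@H]3CC(=O)[C@@H]([C@@H]1CCN(C)C(=O)OC(C)(C)C)[C@]32CC=C | intermediate
9 | pinacol boronate (as 8, with a 3-(pinacolboryl)propyl chain on C12; not isolated) | O1[C@H]2C[C@@](C)(O)C[C@H]3CC(=O)[C@@H]([C@@H]1CCN(C)C(=O)OC(C)(C)C)[C@]32CCCB4OC(C)(C)C(C)(C)O4 | intermediate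
10 | primary alcohol (as 8, with a 3-hydroxypropyl chain on C12) | O1[C@H]2C[C@@](C)(O)C[C@H]3CC(=O)[C@@H]([C@@H]1CCN(C)C(=O)OC(C)(C)C)[C@]32CCCO | intermediate
11 | primary iodide (as 8, with a 3-iodopropyl chain on C12) | O1[C@H]2C[C@@](C)(O)C[C@H]3CC(=O)[C@@H]([C@@H]1CCN(C)C(=O)OC(C)(C)C)[C@]32CCCI | intermediate
12 | secondary amine trifluoroacetate (as 11, with the Boc group removed; not isolated) | O1[C@H]2C[C@@](C)(O)C[C@H]3CC(=O)[C@@H]([C@@H]1CCNC)[C@]32CCCI.OC(=O)C(F)(F)F | intermediate
13 | tetracyclic amino ketone (rings A, B and C with the C3–O–C13 oxolane; N-methyl; 15-hydroxy-15-methyl; 5-ketone) | O1[C@H]2C[C@@](C)(O)C[C@H]3CC(=O)[C@@H]([C@@H]1CCN(C)CCC4)[C@]324 | intermediate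
14 | 3,13,15-triacetate ketone (oxolane opened with inversion at C3; not isolated) | CC(=O)O[C@H]1C[C@@](C)(OC(C)=O)C[C@H]2CC(=O)[C@H]3[C@H](OC(C)=O)CCN(C)CCC[C@@]321 | intermediate
15 | target: (7S,12S,13S,15S)-13,15-diacetoxy-N-methyl (E)-3,4-enone (skeleton numbering) | CC(=O)O[C@H]1C[C@@](C)(OC(C)=O)C[C@H]2CC(=O)/C3=C/CCN(C)CCC[C@@]321 | target

**Count and risks**
Total steps: 8. Longest linear sequence: 8 steps (from 1).

The three steps most likely to fail:

Step 2 (allylation at a para carbon that carries a branched substituent; quinone methide formation and ortho attack compete). The fallback sets out from 1 and comes back at 7. The oxidative allylation is moved to the unhindered phenol: 1 with 4 and PhI(OAc)2 gives 4-(2-oxopropyl)-4-(prop-2-en-1-yl)cyclohexa-2,5-dien-1-one F1. A cinchona-derived primary amine salt then closes ring B by an enantioselective enamine Michael desymmetrisation to the cis-fused 3a-allyl bicyclic enedione F2. F2 and 2 with catalytic base undergo reversible aldol addition, and only the C4 aldolate is drained by 5-exo oxa-Michael addition to the ring A enone, which gives 7.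

Step 3 (retro-aldol cleavage of the C3 alkoxide or a slow ketone Michael addition may intervene). The fallback sets out from 5 and comes back at 7. The two ring closures are separated and the carbon nucleophile is changed: camphorsulfonic acid closes only the oxolane so that 6 is isolated, then pyrrolidine and acetic acid convert its methyl ketone into the pyrrolidine enamine F3, which closes ring B by an enamine Michael addition and is hydrolysed to 7.

Step 8 (the acyloxonium ion may open slowly or the tertiary acetate may ionise). The fallback sets out from 13 and comes back at 15. Me2BBr opens the oxolane by bromide SN2 attack at C3 to give the β-bromo ketone F4 with free 13- and 15-hydroxyls; Et3N eliminates hydrogen bromide to give the 13,15-diol enone F5; Ac2O, DMAP and Et3N then acetylate both hydroxyls to give 15.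

**Further compounds**
F1 | step 2 | 4-(2-oxopropyl)-4-(prop-2-en-1-yl)cyclohexa-2,5-dien-1-one | CC(=O)CC1(CC=C)C=CC(=O)C=C1
F2 | step 2 | cis-3a-(prop-2-en-1-yl)-3,3a,7,7a-tetrahydro-1H-indene-2,6-dione (ring B ketone, ring A enone) | C1=CC(=O)C[C@H]2CC(=O)C[C@]21CC=C
F3 | step 3 | pyrrolidine enamine of the methyl ketone of 6 | O1[C@H]2CC(=O)C=C[C@@]2(CC=C)[C@@H](C(=C)N3CCCC3)[C@@H]1CCN(C)C(=O)OC(C)(C)C
F4 | step 8 | β-bromo ketone (C3–Br with inversion; 13,15-diol; ring C closed) | O[C@H]1C[C@@](C)(O)C[C@H]2CC(=O)[C@H]3[C@H](Br)CCN(C)CCC[C@@]321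
F5 | step 8 | 13,15-diol (E)-enone (deacetyl target) | O[C@H]1C[C@@](C)(O)C[C@H]2CC(=O)/C3=C/CCN(C)CCC[C@@]321
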